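## Structural features

The target (16 below) is a monocyclic 1,2-dioxane, O1–O2–C3–C4–C5–C6, numbered along its C1–C12 chain (C1 ester carbon, C2 methylene, C12 benzylic carbon). C3 carries the CH2CO2Me arm, C4 a methyl group, and the fully substituted C6 a methyl group and the chain C7H2–C8(CH3)=C9H–C10H=C11H–C12H2Ph with 8E and 10E double bonds. C3 (S) and C4 (R) are adjacent and C6 (R) stands 1,3 to C4; in the chair the C3 arm, the C4 methyl and the C6 chain are equatorial and only the C6 methyl is axial. C3 is therefore the thermodynamically preferred epimer and, being β to the ester, can be set by reversible oxa-Michael closure, whereas C4 and C6 cannot be equilibrated. The real difficulty is C6: a peroxide-bearing quaternary carbon whose carbon substituents are CH3, C5H2 and C7H2, so an open-chain trigonal C6 radical or cation has no facial bias, and a tertiary alcohol cannot be turned into a hydroperoxide stereospecifically. Fragile elements are the O–O bond (reductants, low-valent metals, hard carbanions), the β-peroxy ester (E1cB with strong base), the diene with its doubly activated C12 methylene (radicals, singlet oxygen, strong acid) and the geometry of the trisubstituted C8=C9 bond. The key step exploits the homoallylic array O1–C6–C7H2–C8(CH3)=C9: it is the retron of a nucleophilic opening of a cyclopropylcarbinyl cation in which C6, C7 and C8 form a three-membered ring and C9 is the carbinyl carbon.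

## Logic of the disconnections

16 ⇒ 15. The O2–C3 bond is cut. C3 is β to the ester and its configuration is the equatorial one once C4 and C6 are fixed, so it is left to a reversible 6-exo oxa-Michael closure. The ring and one stereocentre disappear. The forward step needs the (E)-enoate and the (6R)-hydroperoxide in the same open chain, and a base mild enough for the O–O bond and the diene.

15 ⇒ 14 (key disconnection). The O1–C6 bond is cut, the C6–C8 bond is restored and the C8=C9 π bond becomes a ring σ bond, with C9 turned into a carbinol carbon. In one sentence, the route is the stereoinvertive ring-opening perhydrolysis of a 1,2-dimethylcyclopropyl alkenyl carbinol at its quaternary ring carbon. The quaternary peroxy centre becomes an all-carbon cyclopropane centre that a reagent can set, the (8E) trisubstituted alkene needs no olefination, and the C9 configuration is irrelevant. The forward step must deliver H2O2 to C6 with inversion, give the 8E geometry and spare enoate and diene.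

14 ⇒ 10 + 11 (through 12 and 13). The C9–C10 bond is cut. The phenylpropenyl unit is added as an alkenylmetal to an aldehyde, which removes nine carbons in one convergent step. The addition must prefer the aldehyde to the enoate and keep the 10E geometry; no control at C9 is needed.

10 ⇒ 7 (through 9 and 8). The C2=C3 bond is cut (Wittig) and the oxidation levels at C3 and C9 are adjusted. The enoate is installed before the peroxide exists, so no functional-group work follows O–O formation. This demands a partial ester reduction without epimerisation at C4, an E-selective olefination next to a free hydroxyl, and oxidation of a neopentyl-type cyclopropylmethanol.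

7 ⇒ 6. The C6–C7 and C7–C8 bonds are cut (removal of the C7 methylene). A hydroxyl-directed, ligand-controlled Simmons–Smith addition to a tetrasubstituted (Z)-allylic alcohol sets C6 absolutely; the alkene geometry decides which of CH3 and C5H2 is cis to the carbinol. Two quaternary centres are traded for one alkene geometry. The reagent must override the remote C4 centre and tolerate the ester.

6 ⇒ 3 + 4 (through 5). The C5–C6 bond is cut. The C4 stereocentre is bought with 4, and the alkene geometry comes from 3 with retention in an sp3–sp2 Negishi coupling. The zinc reagent must form without loss of the stereocentre and couple at a tetrasubstituted iodoalkene bearing a free hydroxyl.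

3 ⇒ 1 (through 2). The C8–CH3 and C6–I bonds are cut. Anti-carbomagnesiation of a propargylic alcohol and iodinolysis give the tetrasubstituted iodoalkene in one step. The methyl group must go to the carbon next to CH2OH and magnesium must end cis to it.

## Other disconnections considered

Alternative 1: the first route that comes to mind cuts O2–C3 by oxa-Michael addition and O1–C6 by radical hydroperoxidation. The precursor would be the 1,1-disubstituted alkene methyl (2E,4R,8E,10E)-4,8-dimethyl-6-methylidene-12-phenyldodeca-2,8,10-trienoate A1. The forward key step is Mukaiyama–Isayama hydroperoxysilylation (Co(thd)2, O2, Et3SiH) of this alkene to the silyl peroxide A2, followed by fluoride- or base-triggered closure. The C6 radical is trigonal, acyclic and flanked by CH3 and two CH2 groups, so oxygen capture cannot be face-selective and A2 would be expected as both C6 epimers. Hydrogen-atom transfer to the conjugated diene would also compete with the 1,1-disubstituted alkene. The chosen plan sets C6 by a stereospecific substitution instead.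

Alternative 2: cut C6–C7 on a preformed ring. The peroxyketal methyl 2-[(3S,4R)-6-methoxy-4,6-dimethyl-1,2-dioxan-3-yl]acetate A3 would be ionised at C6 with TiCl4 and the ring cation so formed trapped with the allylsilane A4 (Hosomi–Sakurai type, with transposition, which also builds the 8E alkene). Stereoelectronically preferred axial attack on the half-chair with the C4 methyl pseudo-equatorial puts the incoming chain trans to that methyl. This is predicted to give the C6 epimer A5; only a methyl nucleophile, for which no peroxide-compatible reagent is established, would give the target. The mechanism therefore argues against this cut.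

Alternative 3: dearomatisation plus an enzyme. Photo-oxygenation of 2,4,6-trimethylphenol A6 gives the symmetric p-peroxyquinol A7, whose nine carbons map onto C3–C8 and the three C-methyl groups. An ene-reductase could desymmetrise this dienone to the (4R,6R)-configured enone A8, setting C4 and C6 in one event, after which the ring bond C3–C8 would be cleaved. The cleavage delivers C8 as a methyl ketone β to the peroxide, as in A9. Turning that ketone into the (8E)-diene needs a basic olefination, which invites E1cB loss of the peroxide or Weitz–Scheffer-type epoxide formation and gives poor E control. C3 also emerges at the wrong oxidation level, and the enzyme must accept a hydroperoxide. The step count would be clearly higher than in the chosen plan.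

Key step: step 8

Assumption: 1, 4 and 11 are taken as commercial, and the facial sense of the dioxaborolane-mediated cyclopropanation is taken from the established model for this ligand class.

## Steps

Step 1
Reactants: 1 but-2-yn-1-ol
Product: 3 (2Z)-3-iodo-2-methylbut-2-en-1-ol, via alkenylmagnesium alkoxide 2 (not isolated)
Conditions: MeMgBr (3 equiv), CuI (10 mol %), THF, 0 °C → reflux; then I2, −78 → 0 °C; aq. NH4Cl
Reagents that add atoms: methylmagnesium bromide C[Mg]Br; iodine II
Why: Copper-catalysed anti-carbomagnesiation of a propargylic alcohol: the magnesium alkoxide directs the methyl group to the carbon next to CH2O and holds magnesium on the distal carbon in a five-membered chelate. Iodinolysis with retention should then place iodine cis to CH2OH (Z); no stereocentre is formed.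

Step 2
Reactants: 4 methyl (2S)-3-bromo-2-methylpropanoate; 3 (2Z)-3-iodo-2-methylbut-2-en-1-ol
Product: 6 methyl (2R,4Z)-6-hydroxy-2,4,5-trimethylhex-4-enoate, via alkylzinc bromide 5 (not isolated)
Conditions: Zn dust, LiCl, THF, 40 °C; then 3, Pd(OAc)2 (2 mol %), SPhos (4 mol %), THF, 25 °C
Reagents that add atoms: none
Why: Zinc insertion into the primary C–Br bond gives the ester-stabilised β-zincio ester without touching the adjacent stereocentre. Negishi coupling with the alkenyl iodide should proceed with retention of the Z geometry and tolerate the free hydroxyl. The bought stereocentre becomes C4 of the target (the descriptor changes from S to R only through the priority change).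

Step 3
Reactants: 6 methyl (2R,4Z)-6-hydroxy-2,4,5-trimethylhex-4-enoate
Product: 7 methyl (2R)-3-[(1S,2R)-2-(hydroxymethyl)-1,2-dimethylcyclopropyl]-2-methylpropanoate
Conditions: Et2Zn, CH2I2, DME, CH2Cl2, −10 °C [Zn(CH2I)2·DME]; (4S,5S)-2-butyl-N,N,N′,N′-tetramethyl-1,3,2-dioxaborolane-4,5-dicarboxamide (1.2 equiv), −10 → 25 °C; ligand removed unchanged by aqueous extraction
Reagents that add atoms: diiodomethane ICI
Why: Hydroxyl-directed asymmetric Simmons–Smith cyclopropanation: the zinc alkoxide–dioxaborolane complex delivers CH2 to one face of the electron-rich tetrasubstituted alkene, and syn addition translates the Z geometry into the cis relationship of the two methyl groups. By the facial model of this ligand class (the (4R,5R) ligand gives the (1S,2S) cyclopropane from (E)-cinnamyl alcohol), the (4S,5S) ligand should give the (1S,2R) ring. Its C1 is the future C6, set with the configuration that inversion in step 8 converts into 6R.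

Step 4
Reactants: 7 methyl (2R)-3-[(1S,2R)-2-(hydroxymethyl)-1,2-dimethylcyclopropyl]-2-methylpropanoate
Product: 8 (2R)-3-[(1S,2R)-2-(hydroxymethyl)-1,2-dimethylcyclopropyl]-2-methylpropanal
Conditions: i-Bu2AlH (2.1 equiv), CH2Cl2, −78 °C; MeOH, then aq. potassium sodium tartrate
Reagents that add atoms: none
Why: Partial reduction of the methyl ester: the first equivalent is consumed by the hydroxyl, the second gives the tetrahedral aluminium hemiacetal, which is stable at −78 °C and releases the aldehyde on work-up. The cold, non-basic quench should keep the α-stereocentre (C4) intact.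

Step 5
Reactants: 8 (2R)-3-[(1S,2R)-2-(hydroxymethyl)-1,2-dimethylcyclopropyl]-2-methylpropanal
Product: 9 methyl (2E,4R)-5-[(1S,2R)-2-(hydroxymethyl)-1,2-dimethylcyclopropyl]-4-methylpent-2-enoate
Conditions: Ph3P=CHCO2Me, CH2Cl2, 25 °C
Reagents that add atoms: methyl (triphenylphosphoranylidene)acetate COC(=O)C=P(c1ccccc1)(c1ccccc1)c1ccccc1
Why: Wittig olefination with a stabilised ylide should be E-selective and is neutral, so the α-stereocentre is not epimerised and the free hydroxyl is tolerated.

Step 6
Reactants: 9 methyl (2E,4R)-5-[(1S,2R)-2-(hydroxymethyl)-1,2-dimethylcyclopropyl]-4-methylpent-2-enoate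
Product: 10 methyl (2E,4R)-5-[(1S,2R)-2-formyl-1,2-dimethylcyclopropyl]-4-methylpent-2-enoate
Conditions: Dess–Martin periodinane, pyridine, CH2Cl2, 0 → 25 °C
Reagents that add atoms: none
Why: Dess–Martin oxidation of the primary cyclopropylmethanol under buffered conditions. The α-carbon is quaternary, so the aldehyde cannot epimerise, and the enoate is inert.

Step 7
Reactants: 11 prop-2-yn-1-ylbenzene; 10 methyl (2E,4R)-5-[(1S,2R)-2-formyl-1,2-dimethylcyclopropyl]-4-methylpent-2-enoate
Product: 14 methyl (2E,4R)-5-[(1S,2R)-2-[(2E)-1-hydroxy-4-phenylbut-2-en-1-yl]-1,2-dimethylcyclopropyl]-4-methylpent-2-enoate, via alkenylzirconocene chloride 12 (not isolated), via alkenyl(methyl)zinc 13 (not isolated)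
Conditions: 11, Cp2Zr(H)Cl, CH2Cl2, 25 °C; Me2Zn, toluene, −65 °C; then 10, 0 °C; aq. NH4Cl
Reagents that add atoms: none
Why: syn-Hydrozirconation of the terminal alkyne fixes the E geometry; transmetalation to zinc gives an alkenylzinc that adds 1,2 to the aldehyde and not to the enoate. The new carbinol centre is not controlled and need not be, because it is erased in step 8; both epimers are carried on.

Step 8
Reactants: 14 methyl (2E,4R)-5-[(1S,2R)-2-[(2E)-1-hydroxy-4-phenylbut-2-en-1-yl]-1,2-dimethylcyclopropyl]-4-methylpent-2-enoate
Product: 15 methyl (2E,4R,6R,8E,10E)-6-hydroperoxy-4,6,8-trimethyl-12-phenyldodeca-2,8,10-trienoate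
Conditions: anhydrous H2O2 in Et2O (ca. 15 equiv), Sc(OTf)3 (5 mol %), Et2O, −40 → 0 °C
Reagents that add atoms: hydrogen peroxide OO
Why: Proposed new method: Sc(OTf)3 ionises the allylic cyclopropylcarbinol (either epimer) to a cation stabilised by the C10=C11 bond and by the ring bonds at C8; H2O2 attacks the quaternary ring carbon C6 opposite the breaking C6–C8 bond, so O1–C6 forms with inversion while the C6–C8 electrons become the C8=C9 π bond. The closest known reaction types are the stereoinvertive substitution at the quaternary carbon of cyclopropylcarbinols by halide, water or alcohol nucleophiles (Julia-type cyclopropylcarbinyl-to-homoallyl opening) and the Lewis acid-mediated perhydrolysis of oxetanes and epoxides at a tertiary carbon; H2O2 has not been shown as the nucleophile in the former. No ring is closed: the three-membered ring is opened, and the dioxane closes in step 9. C6 is controlled by the cyclopropane configuration from step 3 through stereospecific inversion, independent of the C8 and C9 configurations, which are erased. The 8E geometry should follow from the bisected cation conformer that keeps the alkenyl residue beside the C8 methyl and away from the ring; 10E is carried over from step 7. The step needs regioselectivity for C6 over C7, C9 and C11: C6 is the only ring carbon that can carry tertiary cation character, and capture at the allylic termini C9 and C11 is reversible under the acid, whereas ring opening (strain release, conjugated diene) is not. Low temperature and a large excess of H2O2 are meant to suppress loss of a C12 proton and Hock-type cleavage.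

Step 9
Reactants: 15 methyl (2E,4R,6R,8E,10E)-6-hydroperoxy-4,6,8-trimethyl-12-phenyldodeca-2,8,10-trienoate
Product: 16 methyl 2-[(3S,4R,6R)-4,6-dimethyl-6-[(2E,4E)-2-methyl-6-phenylhexa-2,4-dien-1-yl]-1,2-dioxan-3-yl]acetate
Conditions: Et2NH (0.3 equiv), CF3CH2OH, 25 °C
Reagents that add atoms: none
Why: Intramolecular 6-exo-trig oxa-Michael addition of the hydroperoxide to the (E)-enoate closes O2–C3 through a chair with the C4 methyl and the C6 chain equatorial. The addition is reversible under the amine, so the mixture should settle on the (3S) isomer, in which the C3 arm is equatorial and trans to the C4 methyl. The mild base leaves the O–O bond and the diene untouched.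

## Compound list

1 | but-2-yn-1-ol | CC#CCO | starting material
2 | bromomagnesium alkoxide of (2Z)-3-(bromomagnesio)-2-methylbut-2-en-1-ol | Br[Mg]OC/C(C)=C(/C)[Mg]Br | intermediate (not isolated)
3 | (2Z)-3-iodo-2-methylbut-2-en-1-ol | OC/C(C)=C(/C)I | intermediate
4 | methyl (2S)-3-bromo-2-methylpropanoate | COC(=O)[C@H](C)CBr | starting material
5 | [(2S)-3-methoxy-2-methyl-3-oxopropyl]zinc bromide | COC(=O)[C@H](C)C[Zn]Br | intermediate (not isolated)
6 | methyl (2R,4Z)-6-hydroxy-2,4,5-trimethylhex-4-enoate | COC(=O)[C@H](C)C/C(C)=C(/C)CO | intermediate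
7 | methyl (2R)-3-[(1S,2R)-2-(hydroxymethyl)-1,2-dimethylcyclopropyl]-2-methylpropanoate | COC(=O)[C@H](C)C[C@@]1(C)C[C@@]1(C)CO | intermediate
8 | (2R)-3-[(1S,2R)-2-(hydroxymethyl)-1,2-dimethylcyclopropyl]-2-methylpropanal | O=C[C@H](C)C[C@@]1(C)C[C@@]1(C)CO | intermediate
9 | methyl (2E,4R)-5-[(1S,2R)-2-(hydroxymethyl)-1,2-dimethylcyclopropyl]-4-methylpent-2-enoate | COC(=O)/C=C/[C@H](C)C[C@@]1(C)C[C@@]1(C)CO | intermediate
10 | methyl (2E,4R)-5-[(1S,2R)-2-formyl-1,2-dimethylcyclopropyl]-4-methylpent-2-enoate | COC(=O)/C=C/[C@H](C)C[C@@]1(C)C[C@@]1(C)C=O | intermediate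
11 | prop-2-yn-1-ylbenzene | C#CCc1ccccc1 | starting material
12 | chlorobis(cyclopentadienyl)[(1E)-3-phenylprop-1-en-1-yl]zirconium | Cl[Zr](/C=C/Cc1ccccc1)(C1C=CC=C1)C1C=CC=C1 | intermediate (not isolated)
13 | methyl[(1E)-3-phenylprop-1-en-1-yl]zinc | C[Zn]/C=C/Cc1ccccc1 | intermediate (not isolated)
14 | methyl (2E,4R)-5-[(1S,2R)-2-[(2E)-1-hydroxy-4-phenylbut-2-en-1-yl]-1,2-dimethylcyclopropyl]-4-methylpent-2-enoate (both carbinol epimers) | COC(=O)/C=C/[C@H](C)C[C@@]1(C)C[C@@]1(C)C(O)/C=C/Cc1ccccc1 | intermediate
15 | methyl (2E,4R,6R,8E,10E)-6-hydroperoxy-4,6,8-trimethyl-12-phenyldodeca-2,8,10-trienoate | COC(=O)/C=C/[C@H](C)C[C@@](C)(OO)C/C(C)=C/C=C/Cc1ccccc1 | intermediate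
16 | methyl 2-[(3S,4R,6R)-4,6-dimethyl-6-[(2E,4E)-2-methyl-6-phenylhexa-2,4-dien-1-yl]-1,2-dioxan-3-yl]acetate | COC(=O)C[C@@H]1OO[C@@](C)(C/C(C)=C/C=C/Cc2ccccc2)C[C@H]1C | target

## Step count and least certain steps

Total step count: 9. Longest linear sequence: 9 steps (1 → 3 → 6 → 7 → 8 → 9 → 10 → 14 → 15 → 16); 4 and 11 enter in steps 2 and 7.

Step 8 (key step, proposed new method). The most likely failures are capture of the cation by H2O2 at the allylic termini C9 or C11 followed by Hock-type cleavage instead of re-ionisation, and loss of a C12 proton to a phenyl-conjugated triene. Premature opening to a free tertiary cation would erode the C6 configuration, and some 8Z isomer may form. The cation is more delocalised than in the precedents, which lowers the demand for nucleophilic assistance at C6. Fallback with known chemistry, from 14 back to 15: the established invertive bromide substitution of cyclopropylcarbinols (Me3SiBr, CH2Cl2, −40 °C) would give methyl (2E,4R,6R,8E,10E)-6-bromo-4,6,8-trimethyl-12-phenyldodeca-2,8,10-trienoate F1. Silver-assisted perhydrolysis of this tertiary bromide (AgOCOCF3, anhydrous H2O2, Et2O, −40 °C) would then give 15. Participation of the C8=C9 bond in the ionisation is expected to return the hydroperoxide with net retention; any C6 epimer would be removed after step 9.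

Step 3. Methylene transfer to a tetrasubstituted alkene may be slow, and facial selectivity may be poor because the ester competes with the ligand for zinc and both faces of the alkene are similarly hindered. Fallback, from 6 back to 7, with a covalently bound auxiliary instead of a ligand: MnO2 oxidation to methyl (2R,4Z)-2,4,5-trimethyl-6-oxohex-4-enoate F2. Buffered acetalisation with diisopropyl tartrate would give diisopropyl (4R,5R)-2-[(2Z,5R)-6-methoxy-3,5-dimethyl-6-oxohex-2-en-2-yl]-1,3-dioxolane-4,5-dicarboxylate F3; the tartrate antipode must be matched to the required face and is drawn here with the (R,R) ester. Acetal-directed Simmons–Smith cyclopropanation (Et2Zn, CH2I2) would give diisopropyl (4R,5R)-2-[(1R,2S)-2-[(2R)-3-methoxy-2-methyl-3-oxopropyl]-1,2-dimethylcyclopropyl]-1,3-dioxolane-4,5-dicarboxylate F4. Mild acid hydrolysis to methyl (2R)-3-[(1S,2R)-2-formyl-1,2-dimethylcyclopropyl]-2-methylpropanoate F5 and NaBH4 reduction would return 7.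

Step 4. Over-reduction to the primary alcohol and epimerisation at C4 during work-up are the likely failures, since the tetrahedral intermediate of an unhindered methyl ester can collapse before the quench. Fallback, from 7 to 10 (skipping 8 and 9): full reduction with LiBH4 to (2R)-3-[(1S,2R)-2-(hydroxymethyl)-1,2-dimethylcyclopropyl]-2-methylpropan-1-ol F6, then double Dess–Martin oxidation to (1R,2S)-1,2-dimethyl-2-[(2R)-2-methyl-3-oxopropyl]cyclopropane-1-carbaldehyde F7. One equivalent of Ph3P=CHCO2Me should react only at the less hindered aldehyde, whose α-carbon is secondary, leaving the cyclopropanecarbaldehyde with its quaternary α-carbon and giving 10.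

Step 9. Equilibration at C3 may be incomplete, and kinetic closure of the (E)-enoate has poor facial selectivity because the allylic C4 centre is not conformationally locked. Fallback, from 8 to 16, replacing thermodynamic control by allylic 1,3-strain control. Still–Gennari olefination of 8 (methyl bis(2,2,2-trifluoroethyl)phosphonoacetate, KN(SiMe3)2, 18-crown-6, −78 °C) would give methyl (2Z,4R)-5-[(1S,2R)-2-(hydroxymethyl)-1,2-dimethylcyclopropyl]-4-methylpent-2-enoate F8. Repeating the operations of steps 6 to 8 on this material would give in turn methyl (2Z,4R)-5-[(1S,2R)-2-formyl-1,2-dimethylcyclopropyl]-4-methylpent-2-enoate F9, then methyl (2Z,4R)-5-[(1S,2R)-2-[(2E)-1-hydroxy-4-phenylbut-2-en-1-yl]-1,2-dimethylcyclopropyl]-4-methylpent-2-enoate F10, then methyl (2Z,4R,6R,8E,10E)-6-hydroperoxy-4,6,8-trimethyl-12-phenyldodeca-2,8,10-trienoate F11. In the (Z)-enoate the ester forces the C4–H bond into the alkene plane, so the tethered hydroperoxide and the C4 methyl lie on opposite faces. Closure of the last of these under the conditions of step 9 should then give the 3,4-trans ring of 16 kinetically.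

## Further compounds

F1 | step 8 | methyl (2E,4R,6R,8E,10E)-6-bromo-4,6,8-trimethyl-12-phenyldodeca-2,8,10-trienoate | COC(=O)/C=C/[C@H](C)C[C@@](C)(Br)C/C(C)=C/C=C/Cc1ccccc1
F2 | step 3 | methyl (2R,4Z)-2,4,5-trimethyl-6-oxohex-4-enoate | COC(=O)[C@H](C)C/C(C)=C(/C)C=O
F3 | step 3 | diisopropyl (4R,5R)-2-[(2Z,5R)-6-methoxy-3,5-dimethyl-6-oxohex-2-en-2-yl]-1,3-dioxolane-4,5-dicarboxylate | COC(=O)[C@H](C)C/C(C)=C(/C)C1O[C@H]([C@@H](O1)C(=O)OC(C)C)C(=O)OC(C)C
F4 | step 3 | diisopropyl (4R,5R)-2-[(1R,2S)-2-[(2R)-3-methoxy-2-methyl-3-oxopropyl]-1,2-dimethylcyclopropyl]-1,3-dioxolane-4,5-dicarboxylate | COC(=O)[C@H](C)C[C@@]1(C)C[C@@]1(C)C2O[C@H]([C@@H](O2)C(=O)OC(C)C)C(=O)OC(C)C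
F5 | step 3 | methyl (2R)-3-[(1S,2R)-2-formyl-1,2-dimethylcyclopropyl]-2-methylpropanoate | COC(=O)[C@H](C)C[C@@]1(C)C[C@@]1(C)C=O
F6 | step 4 | (2R)-3-[(1S,2R)-2-(hydroxymethyl)-1,2-dimethylcyclopropyl]-2-methylpropan-1-ol | OC[C@H](C)C[C@@]1(C)C[C@@]1(C)CO
F7 | step 4 | (1R,2S)-1,2-dimethyl-2-[(2R)-2-methyl-3-oxopropyl]cyclopropane-1-carbaldehyde | O=C[C@H](C)C[C@@]1(C)C[C@@]1(C)C=O
F8 | step 9 | methyl (2Z,4R)-5-[(1S,2R)-2-(hydroxymethyl)-1,2-dimethylcyclopropyl]-4-methylpent-2-enoate | COC(=O)/C=C\[C@H](C)C[C@@]1(C)C[C@@]1(C)CO
F9 | step 9 | methyl (2Z,4R)-5-[(1S,2R)-2-formyl-1,2-dimethylcyclopropyl]-4-methylpent-2-enoate | COC(=O)/C=C\[C@H](C)C[C@@]1(C)C[C@@]1(C)C=O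
F10 | step 9 | methyl (2Z,4R)-5-[(1S,2R)-2-[(2E)-1-hydroxy-4-phenylbut-2-en-1-yl]-1,2-dimethylcyclopropyl]-4-methylpent-2-enoate | COC(=O)/C=C\[C@H](C)C[C@@]1(C)C[C@@]1(C)C(O)/C=C/Cc1ccccc1
F11 | step 9 | methyl (2Z,4R,6R,8E,10E)-6-hydroperoxy-4,6,8-trimethyl-12-phenyldodeca-2,8,10-trienoate | COC(=O)/C=C\[C@H](C)C[C@@](C)(OO)C/C(C)=C/C=C/Cc1ccccc1
A1 | alternative 1 | methyl (2E,4R,8E,10E)-4,8-dimethyl-6-methylidene-12-phenyldodeca-2,8,10-trienoate | COC(=O)/C=C/[C@H](C)CC(=C)C/C(C)=C/C=C/Cc1ccccc1
A2 | alternative 1 | methyl (2E,4R,8E,10E)-4,6,8-trimethyl-12-phenyl-6-[(triethylsilyl)peroxy]dodeca-2,8,10-trienoate (both C6 epimers) | COC(=O)/C=C/[C@H](C)CC(C)(OO[Si](CC)(CC)CC)C/C(C)=C/C=C/Cc1ccccc1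
A3 | alternative 2 | methyl 2-[(3S,4R)-6-methoxy-4,6-dimethyl-1,2-dioxan-3-yl]acetate | COC(=O)C[C@@H]1OOC(C)(OC)C[C@H]1C
A4 | alternative 2 | trimethyl[(4E)-2-methyl-6-phenylhexa-1,4-dien-3-yl]silane | C=C(C)C([Si](C)(C)C)/C=C/Cc1ccccc1
A5 | alternative 2 | methyl 2-[(3S,4R,6S)-4,6-dimethyl-6-[(2E,4E)-2-methyl-6-phenylhexa-2,4-dien-1-yl]-1,2-dioxan-3-yl]acetate | COC(=O)C[C@@H]1OO[C@](C)(C/C(C)=C/C=C/Cc2ccccc2)C[C@H]1C
A6 | alternative 3 | 2,4,6-trimethylphenol | Cc1cc(C)c(O)c(C)c1
A7 | alternative 3 | 4-hydroperoxy-2,4,6-trimethylcyclohexa-2,5-dien-1-one | CC1=CC(C)(OO)C=C(C)C1=O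
A8 | alternative 3 | (4R,6R)-4-hydroperoxy-2,4,6-trimethylcyclohex-2-en-1-one | C[C@@H]1C[C@@](C)(OO)C=C(C)C1=O
A9 | alternative 3 | methyl 2-[(3S,4R,6R)-4,6-dimethyl-6-(2-oxopropyl)-1,2-dioxan-3-yl]acetate | COC(=O)C[C@@H]1OO[C@@](C)(CC(C)=O)C[C@H]1C
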